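The plan cuts the two trisubstituted C=C bonds of the prenyl chains at C6 (ring A) and C3' (ring B), so that each chain is carried through the synthesis as a sturdy allyl group. One double cross-metathesis with 2-methyl-2-butene, run last under neutral conditions, builds both Me2C=CH termini at once. It exploits the fact that the two side chains are identical, each ortho to a free phenol (7-OH, 4'-OH), and it leaves the base-labile C3–H stereocentre beside the C4 ketone alone. The precursor is unprotected (R)-6-allyl-3-(3-allyl-4-hydroxyphenyl)-7-hydroxychroman-4-one, assembled by ketone α-arylation and made single-handed by enantioselective protonation of its enol silane.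

Key step: step 12

Remark on the structure: the target is (3R)-7-hydroxy-3-[4-hydroxy-3-(3-methylbut-2-enyl)phenyl]-6-(3-methylbut-2-enyl)chroman-4-one, with no 5-OH. The CIP ranking at C3 (C4 > C2 > aryl > H) is the same in compounds 15, 16 and 18, so all three are (R).

Assumption: the (S)-configured chiral acid of step 10 is taken to deliver the (R)-ketone. Should a test run show the opposite sense, the mirror-image catalyst is used and nothing else changes. Enantiomeric purity would be assayed on 15 and 16 by chiral HPLC against racemic 13, and any shortfall made up by recrystallisation of 16 before the key step.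

Step 1
Reactants: 1 4-bromoresorcinol (4-bromobenzene-1,3-diol); 2 3-chloropropanoic acid
Product: 3 1-(5-bromo-2,4-dihydroxyphenyl)-3-chloropropan-1-one
Conditions: CF3SO3H (4 equiv, neat), 80 °C
Reagents that add atoms: none
Why: Friedel–Crafts acylation in triflic acid should go to the one ring carbon that is para to one hydroxyl, ortho to the other and not flanked by both, while the bromine already marks the future C6 of ring A.

Step 2
Reactants: 3 1-(5-bromo-2,4-dihydroxyphenyl)-3-chloropropan-1-one
Product: 4 6-bromo-7-hydroxychroman-4-one
Conditions: 2 M NaOH aq, 0 °C → rt; then HCl aq to pH 2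
Reagents that add atoms: none
Why: intramolecular Williamson etherification (6-exo-tet displacement of chloride by the ortho phenoxide, or the equivalent E1cB/oxa-Michael path) should close the pyranone ring, since the para hydroxyl cannot reach the chloride.

Step 3
Reactants: 4 6-bromo-7-hydroxychroman-4-one
Product: 5 6-bromo-7-(triisopropylsilyloxy)chroman-4-one
Conditions: TIPSCl, imidazole, DMF, rt
Reagents that add atoms: chlorotriisopropylsilane (TIPSCl), CC(C)[Si](Cl)(C(C)C)C(C)C
Why: standard phenol silylation; the bulky triisopropylsilyl ether is chosen because it should withstand the alkoxide base of step 8 and still leave with fluoride in a non-basic medium.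

Step 4
Reactants: 5 6-bromo-7-(triisopropylsilyloxy)chroman-4-one; 6 allyltributylstannane
Product: 7 6-allyl-7-(triisopropylsilyloxy)chroman-4-one
Conditions: Pd(PPh3)4 (5 mol%), toluene, 100 °C
Reagents that add atoms: none
Why: Migita–Kosugi–Stille coupling of an aryl bromide with an allylstannane is neutral and places the allyl group at C6 with full regiocontrol, whereas a Claisen rearrangement of a 7-allyloxychromanone would favour C8.

Step 5
Reactants: 8 4-bromophenol; 9 allyl bromide
Product: 10 1-(allyloxy)-4-bromobenzene
Conditions: K2CO3, acetone, reflux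
Reagents that add atoms: none
Why: Williamson ether synthesis, an SN2 displacement of bromide by the phenoxide.

Step 6
Reactants: 10 1-(allyloxy)-4-bromobenzene
Product: 11 2-allyl-4-bromophenol
Conditions: N,N-diethylaniline, 195 °C
Reagents that add atoms: none
Why: aromatic Claisen rearrangement ([3,3]-sigmatropic shift, then tautomerisation); the para position is blocked by bromine and the two ortho positions are equivalent, so one product is expected.

Step 7
Reactants: 11 2-allyl-4-bromophenol
Product: 12 (2-allyl-4-bromophenoxy)triisopropylsilane
Conditions: TIPSCl, imidazole, DMAP (cat.), DMF, 40 °C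
Reagents that add atoms: chlorotriisopropylsilane (TIPSCl), CC(C)[Si](Cl)(C(C)C)C(C)C
Why: phenol silylation with the same mask as on ring A, so that one reagent later frees both phenols.

Step 8
Reactants: 7 6-allyl-7-(triisopropylsilyloxy)chroman-4-one; 12 (2-allyl-4-bromophenoxy)triisopropylsilane
Product: 13 rac-6-allyl-3-[3-allyl-4-(triisopropylsilyloxy)phenyl]-7-(triisopropylsilyloxy)chroman-4-one
Conditions: Pd2(dba)3 (2.5 mol%), P(t-Bu)3·HBF4 (6 mol%), NaOtBu (2.2 equiv), toluene, 60 °C
Reagents that add atoms: none
Why: Buchwald–Hartwig-type α-arylation of a ketone (oxidative addition of the aryl bromide to zerovalent palladium, enolate binding, reductive elimination) should form the C3–C1' bond once only, because the product rests as a hindered, stabilised enolate; C3 arises racemic here.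

Step 9
Reactants: 13 rac-6-allyl-3-[3-allyl-4-(triisopropylsilyloxy)phenyl]-7-(triisopropylsilyloxy)chroman-4-one
Product: 14 {6-allyl-3-[3-allyl-4-(triisopropylsilyloxy)phenyl]-7-(triisopropylsilyloxy)-2H-chromen-4-yl}oxy(trimethyl)silane
Conditions: TMSOTf (1.5 equiv), Et3N (2.5 equiv), CH2Cl2, 0 °C → rt
Reagents that add atoms: trimethylsilyl trifluoromethanesulfonate (TMSOTf), C[Si](C)(C)OS(=O)(=O)C(F)(F)F
Why: soft enolisation and O-silylation of a ketone; C3 carries the only enolisable hydrogen (C4a is aromatic), so a single tetrasubstituted, prochiral enol silane should form and the racemic centre is erased on purpose.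

Step 10
Reactants: 14 {6-allyl-3-[3-allyl-4-(triisopropylsilyloxy)phenyl]-7-(triisopropylsilyloxy)-2H-chromen-4-yl}oxy(trimethyl)silane
Product: 15 (R)-6-allyl-3-[3-allyl-4-(triisopropylsilyloxy)phenyl]-7-(triisopropylsilyloxy)chroman-4-one
Conditions: (S)-3,3'-bis(2,4,6-triisopropylphenyl)-BINOL N-triflyl thiophosphoramide (5 mol%), PhOH (1.1 equiv), toluene, −20 °C
Reagents that add atoms: none
Why: catalytic enantioselective protonation of the enol silane of an α-aryl cyclic ketone by a chiral Brønsted acid, in which the acid delivers its proton to one enantiotopic face of C3 inside a tight chiral ion pair (catalyst control sets the (R) centre) and phenol, too weak to protonate the enol silane itself, takes the trimethylsilyl group and regenerates the acid.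

Step 11
Reactants: 15 (R)-6-allyl-3-[3-allyl-4-(triisopropylsilyloxy)phenyl]-7-(triisopropylsilyloxy)chroman-4-one
Product: 16 (R)-6-allyl-3-(3-allyl-4-hydroxyphenyl)-7-hydroxychroman-4-one
Conditions: HF·pyridine, pyridine, THF, 0 °C → rt
Reagents that add atoms: none
Why: fluoride cleavage of both aryl silyl ethers in an acidic, non-basic medium generates no phenoxide or free fluoride base, so the enolisable C3–H centre and the allyl groups should be untouched.

Step 12
Reactants: 16 (R)-6-allyl-3-(3-allyl-4-hydroxyphenyl)-7-hydroxychroman-4-one; 17 2-methyl-2-butene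
Product: 18 (R)-7-hydroxy-3-[4-hydroxy-3-(3-methylbut-2-enyl)phenyl]-6-(3-methylbut-2-enyl)chroman-4-one (target)
Conditions: second-generation Grubbs catalyst RuCl2(=CHPh)(H2IMes)(PCy3) (2 × 5 mol%), 1,4-benzoquinone (10 mol%), 2-methyl-2-butene/CH2Cl2 1:1, 35 °C, sealed tube
Reagents that add atoms: none
Why: Olefin cross-metathesis by the Chauvin mechanism: the ruthenium alkylidene adds to each terminal allyl C=C to give a ruthenacyclobutane, and cycloreversion followed by exchange with 2-methyl-2-butene installs the isopropylidene terminus and releases propene. The closest known reaction type is the cross-metathesis of ortho-allylphenols with 2-methyl-2-butene to give ortho-prenylphenols. No ring is closed and no stereocentre is formed, and the trisubstituted product alkenes have no E/Z issue. The step needs cross-metathesis to win over self-metathesis and over migration of the double bond into conjugation: the large excess of the trisubstituted partner should secure the first, benzoquinone should intercept ruthenium hydrides for the second, and the hindered prenyl alkenes, once formed, should not re-enter the cycle. The medium is neutral and only warm, so the C3–H centre beside the C4 ketone should keep its (R) configuration and the free 7-OH and 4'-OH need no protection. Any chain that first picks up the ethylidene end of the partner should be funnelled to the same product by continued exchange with the solvent olefin.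

Compound list
1 | 4-bromoresorcinol (4-bromobenzene-1,3-diol) | Oc1ccc(Br)c(O)c1 | starting material
2 | 3-chloropropanoic acid | OC(=O)CCCl | starting material
3 | 1-(5-bromo-2,4-dihydroxyphenyl)-3-chloropropan-1-one | O=C(CCCl)c1cc(Br)c(O)cc1O | intermediate
4 | 6-bromo-7-hydroxychroman-4-one | O=C1CCOc2cc(O)c(Br)cc21 | intermediate
5 | 6-bromo-7-(triisopropylsilyloxy)chroman-4-one | O=C1CCOc2cc(O[Si](C(C)C)(C(C)C)C(C)C)c(Br)cc21 | intermediate
6 | allyltributylstannane | C=CC[Sn](CCCC)(CCCC)CCCC | starting material
7 | 6-allyl-7-(triisopropylsilyloxy)chroman-4-one | C=CCc1cc2c(cc1O[Si](C(C)C)(C(C)C)C(C)C)OCCC2=O | intermediate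
8 | 4-bromophenol | Oc1ccc(Br)cc1 | starting material
9 | allyl bromide | C=CCBr | starting material
10 | 1-(allyloxy)-4-bromobenzene | C=CCOc1ccc(Br)cc1 | intermediate
11 | 2-allyl-4-bromophenol | C=CCc1cc(Br)ccc1O | intermediate
12 | (2-allyl-4-bromophenoxy)triisopropylsilane | C=CCc1cc(Br)ccc1O[Si](C(C)C)(C(C)C)C(C)C | intermediate
13 | rac-6-allyl-3-[3-allyl-4-(triisopropylsilyloxy)phenyl]-7-(triisopropylsilyloxy)chroman-4-one (racemic at C3) | C=CCc1cc(C2COc3cc(O[Si](C(C)C)(C(C)C)C(C)C)c(CC=C)cc3C2=O)ccc1O[Si](C(C)C)(C(C)C)C(C)C | intermediate
14 | {6-allyl-3-[3-allyl-4-(triisopropylsilyloxy)phenyl]-7-(triisopropylsilyloxy)-2H-chromen-4-yl}oxy(trimethyl)silane | C=CCc1cc(C2=C(O[Si](C)(C)C)c3cc(CC=C)c(O[Si](C(C)C)(C(C)C)C(C)C)cc3OC2)ccc1O[Si](C(C)C)(C(C)C)C(C)C | intermediate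
15 | (R)-6-allyl-3-[3-allyl-4-(triisopropylsilyloxy)phenyl]-7-(triisopropylsilyloxy)chroman-4-one | C=CCc1cc([C@@H]2COc3cc(O[Si](C(C)C)(C(C)C)C(C)C)c(CC=C)cc3C2=O)ccc1O[Si](C(C)C)(C(C)C)C(C)C | intermediate
16 | (R)-6-allyl-3-(3-allyl-4-hydroxyphenyl)-7-hydroxychroman-4-one | C=CCc1cc([C@@H]2COc3cc(O)c(CC=C)cc3C2=O)ccc1O | intermediate
17 | 2-methyl-2-butene | CC=C(C)C | starting material
18 | (R)-7-hydroxy-3-[4-hydroxy-3-(3-methylbut-2-enyl)phenyl]-6-(3-methylbut-2-enyl)chroman-4-one | CC(C)=CCc1cc([C@@H]2COc3cc(O)c(CC=C(C)C)cc3C2=O)ccc1O | target

Total step count: 12. Longest linear sequence: 9 steps (steps 1–4, then 8–12); the ring B branch (steps 5–7) joins at step 8.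

Steps most likely to fail

Step 10. The proton transfer to C3 may discriminate poorly between the two faces of this flat, electron-rich enol silane, or the acid may re-enolise the product and erode its purity. The fallback sets out from racemic ketone 13 and replaces protonation by reduction under dynamic kinetic resolution. Asymmetric transfer hydrogenation with RuCl(p-cymene)[(R,R)-TsDPEN] in HCO2H/Et3N (5:2), EtOAc, 40 °C, should reduce only one of the two equilibrating enantiomers of 13. The enantiomer of the catalyst is the one expected, by analogy with aryl ketones, to give the (4R) alcohol, and the product should be cis-(3R,4R)-6-allyl-3-[3-allyl-4-(triisopropylsilyloxy)phenyl]-7-(triisopropylsilyloxy)chroman-4-ol F1. Oxidation of the benzylic alcohol with Dess–Martin periodinane in CH2Cl2 at 0 °C, a non-basic oxidant, should return the ketone with C3 intact, and the route is rejoined at 15.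

Step 12. Ruthenium hydride may move the allyl double bonds into conjugation, one of the two sites may exchange incompletely, or the free phenols may deactivate the catalyst. The fallback sets out from 15 and runs the metathesis with the phenols still masked. The same catalyst, benzoquinone and 2-methyl-2-butene/CH2Cl2 at 35 °C should give (R)-6-(3-methylbut-2-enyl)-3-[3-(3-methylbut-2-enyl)-4-(triisopropylsilyloxy)phenyl]-7-(triisopropylsilyloxy)chroman-4-one F2. HF·pyridine buffered with pyridine in THF at 0 °C → rt, mild enough for the prenyl groups and the C3 centre, then removes both silyl groups and arrives directly at 18.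

Step 8. The alkoxide base or a palladium hydride may shift the terminal double bonds, the chromanone enolate may open by retro-oxa-Michael elimination, or a silyl ether may be lost. The fallback sets out from 7 and avoids alkoxide altogether. TMSOTf/Et3N in CH2Cl2 at 0 °C should give (6-allyl-7-(triisopropylsilyloxy)-2H-chromen-4-yl)oxy(trimethyl)silane F3. This enol silane is then coupled with aryl bromide 12 through the tin enolate formed in the flask (Bu3SnF, Pd2(dba)3, P(t-Bu)3, toluene, 80 °C), an essentially neutral arylation of an enol silane, and the route is rejoined at 13.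

Further compounds
F1 | step 10 | cis-(3R,4R)-6-allyl-3-[3-allyl-4-(triisopropylsilyloxy)phenyl]-7-(triisopropylsilyloxy)chroman-4-ol | C=CCc1cc([C@@H]2COc3cc(O[Si](C(C)C)(C(C)C)C(C)C)c(CC=C)cc3[C@@H]2O)ccc1O[Si](C(C)C)(C(C)C)C(C)C
F2 | step 12 | (R)-6-(3-methylbut-2-enyl)-3-[3-(3-methylbut-2-enyl)-4-(triisopropylsilyloxy)phenyl]-7-(triisopropylsilyloxy)chroman-4-one | CC(C)=CCc1cc([C@@H]2COc3cc(O[Si](C(C)C)(C(C)C)C(C)C)c(CC=C(C)C)cc3C2=O)ccc1O[Si](C(C)C)(C(C)C)C(C)C
F3 | step 8 | (6-allyl-7-(triisopropylsilyloxy)-2H-chromen-4-yl)oxy(trimethyl)silane | C=CCc1cc2C(O[Si](C)(C)C)=CCOc2cc1O[Si](C(C)C)(C(C)C)C(C)C
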